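The indenone is cut in its five-membered enone ring B (C1, C2, C3, C3a, C7a) at C3a–C3 and C1–C2. One palladium-catalysed annulation makes both bonds: it adds aryl carbon C3a and formyl carbon C1 cis across a C2≡C3 alkyne that already carries the guaiazulenyl group on C2 and the methyl group on C3, and it leaves C1 as the ketone. The feature exploited is the tetrasubstituted C2=C3 bond between the C1 carbonyl and benzo ring A. The precursors are an ortho-bromobenzaldehyde whose second formyl group (the future C4–CHO) is masked as a dioxolane, and guaiazulene bearing a prop-1-ynyl group on C3'.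

Key step: step 7

Numbering: indenone atoms are C1–C7a (ring A is the benzo ring, ring B the enone ring). Azulene atoms carry primes and follow guaiazulene numbering (1'-methyl, 4'-methyl, 7'-isopropyl, bond to the indenone from C3'). No compound of the route has a stereocentre or a stereogenic double bond, so the SMILES carry no stereodescriptors.

Remark on the chemistry: an aryllithium next to a single bromine atom loses LiBr to an aryne even at low temperature, whereas one held between two bromine atoms is stable at −78 °C. The free formyl group of the bromoaldehyde is therefore introduced between two bromine atoms, and the C6 methyl group is added afterwards by cross-coupling.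

Step 1
Reactants: 1 guaiazulene (7-isopropyl-1,4-dimethylazulene)
Product: 3 guaiazulene-3-carbaldehyde (5-isopropyl-3,8-dimethylazulene-1-carbaldehyde), via iminium salt 2 (not isolated)
Conditions: POCl3, DMF, 0 °C to rt; then aq NaOH, 0 °C
Reagents that add atoms: N,N-dimethylformamide CN(C)C=O; water O
Why: Vilsmeier–Haack formylation, in which the chloroiminium ion attacks C3, the only unsubstituted and strongly nucleophilic position of the five-membered ring, and aqueous base hydrolyses iminium salt 2 to the aldehyde.

Step 2
Reactants: 3 guaiazulene-3-carbaldehyde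
Product: 4 3-(2,2-dibromovinyl)-7-isopropyl-1,4-dimethylazulene
Conditions: CBr4, PPh3, Zn dust, CH2Cl2, rt (ylide preformed); then 3, 0 °C to rt
Reagents that add atoms: carbon tetrabromide BrC(Br)(Br)Br
Why: Ramirez gem-dibromoolefination (first half of the Corey–Fuchs sequence), a Wittig-type reaction of Ph3P=CBr2 that works on donor-substituted aryl aldehydes, run in the zinc variant so that no Ph3PBr2 or HBr meets the electron-rich azulene.

Step 3
Reactants: 4 3-(2,2-dibromovinyl)-7-isopropyl-1,4-dimethylazulene
Product: 6 7-isopropyl-1,4-dimethyl-3-(prop-1-yn-1-yl)azulene, via lithium acetylide 5 (not isolated)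
Conditions: n-BuLi (2.1 equiv), THF, −78 °C; then MeI, −78 to 0 °C
Reagents that add atoms: iodomethane CI
Why: Second half of the Corey–Fuchs sequence, in which bromine–lithium exchange and Fritsch–Buttenberg–Wiechell rearrangement at −78 °C give acetylide 5 faster than n-BuLi can add to the seven-membered ring or deprotonate the C4 methyl group, and SN2 methylation of 5 with iodomethane then gives the internal alkyne.

Step 4
Reactants: 7 2,4-dibromobenzaldehyde
Product: 8 2-(2,4-dibromophenyl)-1,3-dioxolane
Conditions: HOCH2CH2OH, p-TsOH·H2O (cat.), toluene, reflux, Dean–Stark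
Reagents that add atoms: ethylene glycol OCCO
Why: Acid-catalysed acetalisation with azeotropic removal of water, which is routine for an ortho-bromobenzaldehyde and masks the formyl group that will become C4–CHO.

Step 5
Reactants: 8 2-(2,4-dibromophenyl)-1,3-dioxolane
Product: 10 2,6-dibromo-3-(1,3-dioxolan-2-yl)benzaldehyde, via aryllithium 9 (not isolated)
Conditions: LiN(iPr)2 (1.1 equiv), THF, −78 °C; then DMF, −78 to −40 °C; aq NH4Cl
Reagents that add atoms: N,N-dimethylformamide CN(C)C=O
Why: Deprotonative lithiation followed by formylation, in which LiN(iPr)2 removes the hydrogen between the two bromine atoms (by far the most acidic one), the doubly bromine-flanked aryllithium 9 is stable at −78 °C, and DMF converts it into the aldehyde on work-up.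

Step 6
Reactants: 10 2,6-dibromo-3-(1,3-dioxolan-2-yl)benzaldehyde
Product: 11 2-bromo-3-(1,3-dioxolan-2-yl)-6-methylbenzaldehyde
Conditions: MeB(OH)2 (1.1 equiv), Pd(PPh3)4 (5 mol %), K2CO3, 1,4-dioxane/H2O, 80 °C
Reagents that add atoms: methylboronic acid CB(O)O
Why: Site-selective Suzuki–Miyaura coupling, in which oxidative addition should prefer C6–Br (one ortho substituent) over C2–Br (wedged between formyl and dioxolanyl), and the bromide left in 11 is both hindered and on a more electron-rich ring, which guards against double methylation.

Step 7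
Reactants: 11 2-bromo-3-(1,3-dioxolan-2-yl)-6-methylbenzaldehyde; 6 7-isopropyl-1,4-dimethyl-3-(prop-1-yn-1-yl)azulene
Product: 12 4-(1,3-dioxolan-2-yl)-2-(5-isopropyl-3,8-dimethylazulen-1-yl)-3,7-dimethyl-1H-inden-1-one
Conditions: Pd(OAc)2 (10 mol %), Na2CO3, Bu4NCl, DMF, 100 °C, argon
Reagents that add atoms: none
Why: Zerovalent palladium, formed in situ from Pd(OAc)2, inserts into the C–Br bond of 11, and the arylpalladium bromide adds syn across the triple bond of 6 with the aryl carbon (future C3a) on the methyl-bearing carbon (C3) and palladium on the azulene-bearing carbon (C2). The vinylpalladium then adds to the neighbouring formyl carbon (C1), closing ring B by a 5-exo-trig attack on C=O, and β-hydride elimination from the palladium alkoxide gives the C1 ketone while Na2CO3 takes up HBr and returns zerovalent palladium. The closest known reaction type is the Larock annulation of ortho-halobenzaldehydes with internal alkynes to 2,3-disubstituted indenones. No stereocentre is formed. The step needs regioselective insertion, which the size difference between methyl and the peri-methylated azulenyl group should secure, reinforced by the doubly ortho-substituted arylpalladium; chloride from Bu4NCl keeps palladium neutral so that this steric bias, and not the donor polarisation of the alkyne, decides. The ketone arises at the correct oxidation level, so the azulene meets neither an oxidant nor a strong acid, and the crowded C2–C3' bond was already made at an unhindered sp carbon.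

Step 8
Reactants: 12 4-(1,3-dioxolan-2-yl)-2-(5-isopropyl-3,8-dimethylazulen-1-yl)-3,7-dimethyl-1H-inden-1-one
Product: 13 2-(5-isopropyl-3,8-dimethylazulen-1-yl)-3,7-dimethyl-1-oxo-1H-indene-4-carbaldehyde (target)
Conditions: 1 M aq HCl, THF, rt, argon
Reagents that add atoms: water O
Why: Acid-catalysed hydrolysis of an aryl dioxolane, under which the enone and the azulene (C1' and C3' both substituted) should be inert at room temperature.

Compound list
1 | guaiazulene (7-isopropyl-1,4-dimethylazulene) | c1cc(C)c2cc(C(C)C)ccc(C)c1-2 | starting material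
2 | [(5-isopropyl-3,8-dimethylazulen-1-yl)methylene]dimethyliminium dichlorophosphate (not isolated) | C[N+](C)=Cc1cc(C)c2cc(C(C)C)ccc(C)c1-2.[O-]P(=O)(Cl)Cl | intermediate
3 | guaiazulene-3-carbaldehyde (5-isopropyl-3,8-dimethylazulene-1-carbaldehyde) | O=Cc1cc(C)c2cc(C(C)C)ccc(C)c1-2 | intermediate
4 | 3-(2,2-dibromovinyl)-7-isopropyl-1,4-dimethylazulene | BrC(Br)=Cc1cc(C)c2cc(C(C)C)ccc(C)c1-2 | intermediate
5 | lithium (7-isopropyl-1,4-dimethylazulen-3-yl)acetylide (not isolated) | [Li]C#Cc1cc(C)c2cc(C(C)C)ccc(C)c1-2 | intermediate
6 | 7-isopropyl-1,4-dimethyl-3-(prop-1-yn-1-yl)azulene | CC#Cc1cc(C)c2cc(C(C)C)ccc(C)c1-2 | intermediate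
7 | 2,4-dibromobenzaldehyde | O=Cc1ccc(Br)cc1Br | starting material
8 | 2-(2,4-dibromophenyl)-1,3-dioxolane | Brc1ccc(C2OCCO2)c(Br)c1 | intermediate
9 | [2,6-dibromo-3-(1,3-dioxolan-2-yl)phenyl]lithium (not isolated) | [Li]c1c(Br)ccc(C2OCCO2)c1Br | intermediate
10 | 2,6-dibromo-3-(1,3-dioxolan-2-yl)benzaldehyde | O=Cc1c(Br)ccc(C2OCCO2)c1Br | intermediate
11 | 2-bromo-3-(1,3-dioxolan-2-yl)-6-methylbenzaldehyde | O=Cc1c(C)ccc(C2OCCO2)c1Br | intermediate
12 | 4-(1,3-dioxolan-2-yl)-2-(5-isopropyl-3,8-dimethylazulen-1-yl)-3,7-dimethyl-1H-inden-1-one | CC1=C(c2cc(C)c3cc(C(C)C)ccc(C)c2-3)C(=O)c2c(C)ccc(C3OCCO3)c21 | intermediate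
13 | 2-(5-isopropyl-3,8-dimethylazulen-1-yl)-3,7-dimethyl-1-oxo-1H-indene-4-carbaldehyde | CC1=C(c2cc(C)c3cc(C(C)C)ccc(C)c2-3)C(=O)c2c(C)ccc(C=O)c21 | target

Total step count: 8. Longest linear sequence: 5 steps (steps 1, 2, 3, 7, 8 from guaiazulene; equally steps 4, 5, 6, 7, 8 from 2,4-dibromobenzaldehyde).

Steps most likely to fail

Step 7. Oxidative addition at the doubly ortho-substituted C–Br bond may be slow, the alkyne may insert in the opposite sense, or the azulene may be lost thermally at 100 °C. The fallback reverses the polarity of the arene; it sets out from 11 and 6 and comes back at 12. Miyaura borylation of 11 (B2pin2, Pd(dppf)Cl2, KOAc, 1,4-dioxane, 90 °C) should give 3-(1,3-dioxolan-2-yl)-6-methyl-2-(4,4,5,5-tetramethyl-1,3,2-dioxaborolan-2-yl)benzaldehyde F1. With [Rh(OH)(cod)]2 in 1,4-dioxane/H2O at 60 °C the aryl group of F1 should add across 6 and the alkenylrhodium should close onto the formyl group, a known route from 2-formylarylboron reagents and internal alkynes to indenols. This should give racemic 4-(1,3-dioxolan-2-yl)-2-(5-isopropyl-3,8-dimethylazulen-1-yl)-3,7-dimethyl-1H-inden-1-ol F2, which MnO2 (CH2Cl2, rt) should oxidise to 12.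

Step 3. A proton may pass from the acidic C4 methyl group of the azulene to the acetylide before methylation, so that the methyl group ends on the wrong carbon, or n-BuLi may add to the seven-membered ring. The fallback uses no organolithium; it sets out from 4 and comes back at 6. Bu4NF·3H2O (DMF, 60 °C) should remove HBr from 4 to give 3-(bromoethynyl)-7-isopropyl-1,4-dimethylazulene F3, and Negishi coupling of F3 with MeZnCl (Pd(PPh3)4, THF, rt) should give 6.

Step 2. The olefination may be sluggish because the formyl group is deactivated by conjugation with the azulene and crowded by the peri C4 methyl group, and the electron-rich dibromoalkene may decompose during isolation. The fallback does not pass through the aldehyde; it sets out from 1 and comes back at 5. Gold-catalysed C–H alkynylation of 1 at C3 with 1-[(triisopropylsilyl)ethynyl]-1,2-benziodoxol-3(1H)-one (AuCl, MeCN, rt) should give 7-isopropyl-1,4-dimethyl-3-[(triisopropylsilyl)ethynyl]azulene F4. Bu4NF (THF, 0 °C) should free 3-ethynyl-7-isopropyl-1,4-dimethylazulene F5, and one equivalent of n-BuLi (THF, −78 °C) should convert F5 into lithium acetylide 5, which is methylated as in step 3.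

Further compounds
F1 | step 7 | 3-(1,3-dioxolan-2-yl)-6-methyl-2-(4,4,5,5-tetramethyl-1,3,2-dioxaborolan-2-yl)benzaldehyde | O=Cc1c(C)ccc(C2OCCO2)c1B1OC(C)(C)C(C)(C)O1
F2 | step 7 | racemic 4-(1,3-dioxolan-2-yl)-2-(5-isopropyl-3,8-dimethylazulen-1-yl)-3,7-dimethyl-1H-inden-1-ol | CC1=C(c2cc(C)c3cc(C(C)C)ccc(C)c2-3)C(O)c2c(C)ccc(C3OCCO3)c21
F3 | step 3 | 3-(bromoethynyl)-7-isopropyl-1,4-dimethylazulene | BrC#Cc1cc(C)c2cc(C(C)C)ccc(C)c1-2
F4 | step 2 | 7-isopropyl-1,4-dimethyl-3-[(triisopropylsilyl)ethynyl]azulene | CC(C)[Si](C#Cc1cc(C)c2cc(C(C)C)ccc(C)c1-2)(C(C)C)C(C)C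
F5 | step 2 | 3-ethynyl-7-isopropyl-1,4-dimethylazulene | C#Cc1cc(C)c2cc(C(C)C)ccc(C)c1-2
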